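The 18-membered ring is opened at the aryl C–O bond between the oxygen on the meta-substituted ring A and the ring D carbon that lies para to the ring D hydroxyl and ortho to the ethylene bridge. That para relationship (and the ortho one between OH and ether carbon on ring C) lets both hydroxyls travel as formyl groups, which activate C–F bonds for SNAr and become OH in one final double Baeyer–Villiger oxidation. The key step closes the macrocycle by SNAr in one protecting-group-free operation. Its precursor is an open-chain bis(bibenzyl): one free ring A phenol, one ring D fluoride para to CHO, and the B–O–C ether already in place.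

Key step: step 7

Ring labels:
- A is the 1,3-disubstituted ring (O, CH2).
- B is the 1,4-disubstituted ring (O, CH2).
- C is the ring whose OH is ortho to the B–O ether carbon and para to its CH2.
- D is the ring whose OH is para to the A–O ether carbon and meta to its CH2.

Assumption: the structure carries no stereodescriptor, so the macrocycle is treated as achiral and conformationally mobile, and no step has to set configuration.

Step 1
Reactants: 1 4-iodophenol; 2 4-bromo-2-fluorobenzaldehyde
Product: 3 4-bromo-2-(4-iodophenoxy)benzaldehyde
Conditions: K2CO3, DMF, 90 °C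
Reagents that add atoms: none
Why: SNAr (addition–elimination) in which the ortho formyl group of 2 stabilises the Meisenheimer adduct at C–F, fluoride leaves far faster than the para bromide, and the aryl iodide is inert to carbonate.

Step 2
Reactants: 3 4-bromo-2-(4-iodophenoxy)benzaldehyde; 4 3-ethynylphenol
Product: 5 4-bromo-2-{4-[(3-hydroxyphenyl)ethynyl]phenoxy}benzaldehyde
Conditions: PdCl2(PPh3)2 (cat.), CuI (cat.), Et3N, THF, 0 °C to rt, 1.0 equiv of 4
Reagents that add atoms: none
Why: Sonogashira coupling in which oxidative addition into C–I is much faster than into C–Br at or below room temperature, so one equivalent of alkyne should go to ring B only, while the free phenol and the aldehyde tolerate Pd/Cu/Et3N.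

Step 3
Reactants: 6 3-bromo-4-fluorobenzaldehyde; 7 trimethylsilylacetylene
Product: 8 4-fluoro-3-[(trimethylsilyl)ethynyl]benzaldehyde
Conditions: PdCl2(PPh3)2 (cat.), CuI (cat.), Et3N, THF, 50 °C
Reagents that add atoms: none
Why: Sonogashira coupling at the C–Br bond, run with a tertiary amine because it can neither displace the activated fluoride nor condense with the aldehyde.

Step 4
Reactants: 8 4-fluoro-3-[(trimethylsilyl)ethynyl]benzaldehyde
Product: 9 3-ethynyl-4-fluorobenzaldehyde
Conditions: K2CO3 (cat.), MeOH/CH2Cl2, 0 °C
Reagents that add atoms: none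
Why: Base-catalysed protodesilylation of the alkynylsilane by methanol, fast enough at 0 °C that methoxide attack on the C–F bond should not compete.

Step 5
Reactants: 5 4-bromo-2-{4-[(3-hydroxyphenyl)ethynyl]phenoxy}benzaldehyde; 9 3-ethynyl-4-fluorobenzaldehyde
Product: 10 4-[(2-fluoro-5-formylphenyl)ethynyl]-2-{4-[(3-hydroxyphenyl)ethynyl]phenoxy}benzaldehyde (diyne dialdehyde)
Conditions: PdCl2(PPh3)2 (cat.), CuI (cat.), Et3N, THF, 60 °C, degassed, slow addition of 9
Reagents that add atoms: none
Why: Sonogashira coupling at a C–Br bond activated by the para formyl group, in which Et3N is too weak a base to start phenoxide SNAr at the fluoride and slow addition of 9 limits Glaser homocoupling.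

Step 6
Reactants: 10 diyne dialdehyde
Product: 11 4-[2-(2-fluoro-5-formylphenyl)ethyl]-2-{4-[2-(3-hydroxyphenyl)ethyl]phenoxy}benzaldehyde (seco fluoro dialdehyde)
Conditions: H2 (1 atm), 10% Pd/C, Ph2S (cat.), EtOAc, rt
Reagents that add atoms: none
Why: Chemoselective heterogeneous hydrogenation on sulfide-poisoned Pd/C, which should saturate both diarylalkynes to CH2CH2 bridges while leaving the aromatic aldehydes, the C–F bond and the diaryl ether untouched.

Step 7
Reactants: 11 seco fluoro dialdehyde
Product: 12 macrocyclic dialdehyde (the dihydroptychantol A ring system with CHO in place of both OH groups)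
Conditions: Cs2CO3, 4 Å MS, DMSO, 110 °C, argon, syringe-pump addition of 11 (final ca. 2 mM)
Reagents that add atoms: none
Why: Cs2CO3 deprotonates the only acidic group, the ring A phenol, and the phenoxide adds to the fluorine-bearing ring D carbon to give a Meisenheimer adduct whose charge is delocalised onto the para formyl oxygen, after which loss of fluoride restores aromaticity (addition–elimination, SNAr). The closest known reaction type is the SNAr macrocyclisation of activated aryl fluorides to cyclophane diaryl ethers, together with the intermolecular coupling of phenols with 4-fluorobenzaldehydes. One ring is closed, the 18-membered macrocycle (shortest path), by end-to-end attack of O on an sp2 carbon with the C–F bond exocyclic to the new ring, and the two flexible CH2CH2 bridges let the phenoxide approach perpendicular to ring D. No stereocentre is formed. Site selectivity is secured by the substrate, which holds one nucleophile (both future hydroxyls are formyl groups) and one fluoride, while the only other activated leaving group, the ring B aryloxide ortho to the ring C formyl, is a far poorer nucleofuge and could be reached only through a strained 12-membered paracyclophane-like transition state. Ring closure against oligomerisation is secured by slow addition to about 2 mM, and the non-enolisable aldehydes should tolerate hot carbonate.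

Step 8
Reactants: 12 macrocyclic dialdehyde
Product: 14 dihydroptychantol A, via macrocyclic bis(formate) 13 (not isolated)
Conditions: mCPBA, CH2Cl2, 0 °C to reflux; then K2CO3 (cat.), MeOH, rt, argon
Reagents that add atoms: mCPBA, O=C(OO)c1cccc(Cl)c1
Why: Double Baeyer–Villiger oxidation (Dakin-type overall) in which aryl migration should win over hydride migration because each migrating carbon has an aryloxy donor ortho (ring C) or para (ring D) to it, and the phenols stay masked as formates until the oxidant is gone and methanolysis releases them.

Compound list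
1 | 4-iodophenol | Oc1ccc(I)cc1 | starting material
2 | 4-bromo-2-fluorobenzaldehyde | O=Cc1ccc(Br)cc1F | starting material
3 | 4-bromo-2-(4-iodophenoxy)benzaldehyde | O=Cc1ccc(Br)cc1Oc1ccc(I)cc1 | intermediate
4 | 3-ethynylphenol | C#Cc1cccc(O)c1 | starting material
5 | 4-bromo-2-{4-[(3-hydroxyphenyl)ethynyl]phenoxy}benzaldehyde | O=Cc1ccc(Br)cc1Oc1ccc(cc1)C#Cc1cccc(O)c1 | intermediate
6 | 3-bromo-4-fluorobenzaldehyde | O=Cc1ccc(F)c(Br)c1 | starting material
7 | trimethylsilylacetylene | C#C[Si](C)(C)C | starting material
8 | 4-fluoro-3-[(trimethylsilyl)ethynyl]benzaldehyde | O=Cc1ccc(F)c(c1)C#C[Si](C)(C)C | intermediate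
9 | 3-ethynyl-4-fluorobenzaldehyde | O=Cc1ccc(F)c(c1)C#C | intermediate
10 | diyne dialdehyde | O=Cc1ccc(cc1Oc1ccc(cc1)C#Cc1cccc(O)c1)C#Cc1cc(C=O)ccc1F | intermediate
11 | seco fluoro dialdehyde | O=Cc1ccc(cc1Oc1ccc(cc1)CCc1cccc(O)c1)CCc1cc(C=O)ccc1F | intermediate
12 | macrocyclic dialdehyde | O=Cc1ccc2c(c1)CCc1ccc(C=O)c(c1)Oc1ccc(cc1)CCc1cccc(c1)O2 | intermediate
13 | macrocyclic bis(formate) | O=COc1ccc2c(c1)CCc1ccc(OC=O)c(c1)Oc1ccc(cc1)CCc1cccc(c1)O2 | intermediate
14 | dihydroptychantol A | Oc1ccc2c(c1)CCc1ccc(O)c(c1)Oc1ccc(cc1)CCc1cccc(c1)O2 | target

Total step count: 8. Longest linear sequence: 6 (steps 1, 2, 5, 6, 7, 8; the branch through steps 3 and 4 is equally long).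

Steps most likely to fail

1. Step 7.
- Risk: the fluoride is activated by a single formyl group and flanked by the ortho alkyl chain. Ring closure at high dilution may therefore be slower than intermolecular etherification, and oligomerisation or slow decay of the aldehydes on long heating could take over.
- Fallback: it sets out from 5 and comes back at 12, and it replaces addition–elimination by metal-catalysed C–O bond formation. Commercial 3-bromo-4-chlorobenzaldehyde (O=Cc1ccc(Cl)c(Br)c1) would be coupled with 7 at its C–Br bond (Sonogashira) to give 4-chloro-3-[(trimethylsilyl)ethynyl]benzaldehyde F1. Desilylation (K2CO3, MeOH) would give 4-chloro-3-ethynylbenzaldehyde F2. Sonogashira coupling of F2 with 5 would give the chloro diyne dialdehyde F3, and hydrogenation over Pd/C–Ph2S, which spares aryl chlorides, would give the chloro seco dialdehyde F4. An intramolecular Pd-catalysed diaryl ether coupling of Buchwald–Hartwig type (Pd(OAc)2, t-BuXPhos, K3PO4, toluene, 100 °C, slow addition) would then join the ring A oxygen to the ring D carbon and give 12.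

2. Step 6.
- Risk: over-reduction of the formyl groups to benzylic alcohol or methyl, or stalling at the stilbene stage on the poisoned catalyst.
- Fallback: it sets out from 10 and comes back at 11, and it takes the aldehydes out of play instead of relying on catalyst selectivity. Treating 10 with HC(OMe)3 and cat. TsOH in MeOH would give the diyne bis(dimethyl acetal) F5. Hydrogenation over unpoisoned Pd/C in EtOAc with a trace of Et3N would give the saturated bis(dimethyl acetal) F6. Dilute HCl in THF would release 11.

3. Step 2.
- Risk: loss of halide discrimination, with coupling also at the formyl-activated C–Br bond and double alkynylation.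
- Fallback: it sets out from 4 and comes back at 5, and it builds the A–B tolane before any bromide is present. Compound 4 would be protected (MOMCl, iPr2NEt, CH2Cl2) as 1-ethynyl-3-(methoxymethoxy)benzene F7. Sonogashira coupling with 1 would give 4-{[3-(methoxymethoxy)phenyl]ethynyl}phenol F8. Etherification with 2 under the SNAr conditions of step 1 would give 4-bromo-2-(4-{[3-(methoxymethoxy)phenyl]ethynyl}phenoxy)benzaldehyde F9, since the MOM ether resists carbonate and fluoride. Aqueous HCl in THF would unmask the phenol to give 5.

Further compounds
F1 | step 7 | 4-chloro-3-[(trimethylsilyl)ethynyl]benzaldehyde | O=Cc1ccc(Cl)c(c1)C#C[Si](C)(C)C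
F2 | step 7 | 4-chloro-3-ethynylbenzaldehyde | O=Cc1ccc(Cl)c(c1)C#C
F3 | step 7 | chloro diyne dialdehyde | O=Cc1ccc(cc1Oc1ccc(cc1)C#Cc1cccc(O)c1)C#Cc1cc(C=O)ccc1Cl
F4 | step 7 | chloro seco dialdehyde | O=Cc1ccc(cc1Oc1ccc(cc1)CCc1cccc(O)c1)CCc1cc(C=O)ccc1Cl
F5 | step 6 | diyne bis(dimethyl acetal) | COC(OC)c1ccc(cc1Oc1ccc(cc1)C#Cc1cccc(O)c1)C#Cc1cc(ccc1F)C(OC)OC
F6 | step 6 | saturated bis(dimethyl acetal) | COC(OC)c1ccc(cc1Oc1ccc(cc1)CCc1cccc(O)c1)CCc1cc(ccc1F)C(OC)OC
F7 | step 2 | 1-ethynyl-3-(methoxymethoxy)benzene | C#Cc1cccc(OCOC)c1
F8 | step 2 | 4-{[3-(methoxymethoxy)phenyl]ethynyl}phenol | Oc1ccc(cc1)C#Cc1cccc(OCOC)c1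
F9 | step 2 | 4-bromo-2-(4-{[3-(methoxymethoxy)phenyl]ethynyl}phenoxy)benzaldehyde | O=Cc1ccc(Br)cc1Oc1ccc(cc1)C#Cc1cccc(OCOC)c1
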